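**Retrosynthetic overview**

1. Numbering used here: C1 is the quinone carbonyl peri to the side chain, C2 the acetoxy carbon, C3 the isopropyl carbon, C4 the second carbonyl, C4a/C8a the ring-fusion carbons, C7 the methyl carbon and C8 the chain carbon.
2. The acetate is removed last, which leads back to salvipisone 15.
3. The quinone ring is cut at C8a–C1 and C2–C3. The enabling feature is that C1–C2 is an acetate-type two-carbon unit lying between the aromatic carbon C8a and C3, the enolisable α-carbon of the C4 aryl ketone. Because a 2-hydroxy-1,4-naphthoquinone is the air-oxidised form of a naphthalene-1,3-diol, aryl triflate 11 and zinc ester enolate 12 should give the whole oxygenated ring by α-arylation, Dieckmann condensation and autoxidation in one flask.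
4. The contiguous C4a(acyl)–C8a(O)–C8(chain)–C7(Me) pattern of 11 maps onto m-cresol: ortho-Fries acylation para to the methyl group, an ortho-Claisen rearrangement that the acyl group forces to C8, and hydroboration/Suzuki extension of allyl to the 4-methylpent-4-enyl chain. The phenol oxygen ends as the triflate leaving group on C8a.
5. Ring order: the benzo ring is bought with 1; the quinone ring is the only ring made, in step 7.

Key step: step 7

Remark: (2-tert-butoxy-2-oxoethyl)zinc chloride 12 is taken as the commercial solution in diethyl ether.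

**Route**

Step 1
Reactants: 1 3-methylphenol (m-cresol); 2 3-methylbutanoyl chloride
Product: 4 1-(2-hydroxy-4-methylphenyl)-3-methylbutan-1-one, via 3-methylphenyl 3-methylbutanoate 3 (not isolated)
Conditions: 2 (1.1 equiv), neat, 60 °C; then AlCl3 (1.5 equiv), 140 °C; ice/aq. HCl
Reagents that add atoms: none
Why: O-acylation followed by a high-temperature, thermodynamically controlled ortho-Fries rearrangement should deliver the acyl group to the unhindered ortho carbon para to the methyl group, where the product is held as its aluminium chelate.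

Step 2
Reactants: 4 1-(2-hydroxy-4-methylphenyl)-3-methylbutan-1-one; 5 allyl bromide (3-bromoprop-1-ene)
Product: 6 3-methyl-1-[4-methyl-2-(prop-2-en-1-yloxy)phenyl]butan-1-one
Conditions: K2CO3, KI (cat.), DMF, 60 °C
Reagents that add atoms: none
Why: Williamson etherification of the phenoxide with a reactive allylic bromide should proceed cleanly in a dipolar aprotic solvent despite the hydrogen-bonded phenol.

Step 3
Reactants: 6 3-methyl-1-[4-methyl-2-(prop-2-en-1-yloxy)phenyl]butan-1-one
Product: 7 1-[2-hydroxy-4-methyl-3-(prop-2-en-1-yl)phenyl]-3-methylbutan-1-one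
Conditions: N,N-diethylaniline, 200 °C, sealed tube
Reagents that add atoms: none
Why: The aromatic Claisen rearrangement can rearomatise only through the single free ortho carbon (between oxygen and methyl) because the other ortho position carries the acyl group, and the product is stabilised by its O–H···O=C hydrogen bond.

Step 4
Reactants: 7 1-[2-hydroxy-4-methyl-3-(prop-2-en-1-yl)phenyl]-3-methylbutan-1-one
Product: 8 1-{2-hydroxy-4-methyl-3-[3-(4,4,5,5-tetramethyl-1,3,2-dioxaborolan-2-yl)propyl]phenyl}-3-methylbutan-1-one
Conditions: HBpin (2.5 equiv), [Ir(cod)Cl]2 (1.5 mol%), dppm (3 mol%), CH2Cl2, 23 °C; aq. NH4Cl work-up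
Reagents that add atoms: pinacolborane, CC1(C)OBOC1(C)C
Why: Iridium-catalysed hydroboration with pinacolborane is anti-Markovnikov selective for terminal alkenes and, unlike stoichiometric dialkylboranes, should leave the aryl ketone untouched; the excess reagent covers transient O-borylation of the phenol, which is reversed on work-up.

Step 5
Reactants: 8 1-{2-hydroxy-4-methyl-3-[3-(4,4,5,5-tetramethyl-1,3,2-dioxaborolan-2-yl)propyl]phenyl}-3-methylbutan-1-one; 9 2-bromopropene
Product: 10 1-[2-hydroxy-4-methyl-3-(4-methylpent-4-en-1-yl)phenyl]-3-methylbutan-1-one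
Conditions: 9 (3 equiv), Pd(OAc)2 (2 mol%), RuPhos (4 mol%), KOH (4 equiv), THF/H2O 10:1, 70 °C, sealed tube
Reagents that add atoms: none
Why: B-alkyl Suzuki–Miyaura coupling of a primary alkyl pinacol boronate with an alkenyl bromide under hydroxide activation, where the bulky dialkylbiarylphosphine favours reductive elimination over β-hydride elimination, should install the isopropenyl terminus.

Step 6
Reactants: 10 1-[2-hydroxy-4-methyl-3-(4-methylpent-4-en-1-yl)phenyl]-3-methylbutan-1-one
Product: 11 3-methyl-6-(3-methylbutanoyl)-2-(4-methylpent-4-en-1-yl)phenyl trifluoromethanesulfonate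
Conditions: Tf2O (1.2 equiv), pyridine (3 equiv), CH2Cl2, −10 → 0 °C
Reagents that add atoms: trifluoromethanesulfonic anhydride, O=S(=O)(OS(=O)(=O)C(F)(F)F)C(F)(F)F
Why: O-sulfonylation of the phenol with the pyridine-buffered anhydride should turn the C8a oxygen into a cross-coupling handle without exposing the isopropenyl group to free acid.

Step 7
Reactants: 11 3-methyl-6-(3-methylbutanoyl)-2-(4-methylpent-4-en-1-yl)phenyl trifluoromethanesulfonate; 12 (2-tert-butoxy-2-oxoethyl)zinc chloride
Product: 15 salvipisone (3-hydroxy-6-methyl-5-(4-methylpent-4-en-1-yl)-2-(propan-2-yl)naphthalene-1,4-dione), via arylacetic ester 13 (not isolated), via naphthalene-1,3-diol 14 (not isolated)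
Conditions: 12 (1.5 equiv), Pd2(dba)3 (2.5 mol%), XPhos (10 mol%), THF/Et2O, 23 °C; then NaOMe (6 equiv), MeOH, 45 °C; then O2 (1 atm), 23 °C; cold aq. citric acid
Reagents that add atoms: dioxygen, O=O
Why: Zerovalent palladium should insert into the C8a–OTf bond (activated by the ortho acyl group), transmetalate with zinc ester enolate 12 and reductively eliminate to forge C8a–C1 in arylacetic ester 13, the known palladium-catalysed coupling of Reformatsky reagents with aryl halides and triflates (Negishi-type α-arylation). NaOMe then generates the C3 enolate of the aryl ketone, which attacks the ester carbonyl C2 in a Dieckmann condensation, a 6-(enolendo)-exo-trig closure of the future quinone ring driven by aromatisation to the naphthalene-1,3-diolate 14. The electron-rich diolate should be autoxidised by O2 at C1, its only unsubstituted position and one that is ortho and para to the two oxygens, to give the 2-hydroxy-1,4-quinone; this alkoxide/air conversion of (2-acylphenyl)acetates into hydroxynaphthoquinones is itself a known reaction type. No stereocentre is formed. The orientation of the ring is fixed because the only leaving group sits on C8a between the acyl group and the chain, so C1 must end peri to the chain, and the condensation can only close C3 onto C2 because attack of the C1 enolate on the C4 ketone would need a four-membered ring. Chemoselectivity rests on the tolerance of zinc enolates for ketones at room temperature and on transmetalation at ambient temperature outrunning 6-exo Heck cyclisation of the arylpalladium onto the isopropenyl group.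

Step 8
Reactants: 15 salvipisone
Product: 16 acetylsalvipisone (7-methyl-8-(4-methylpent-4-en-1-yl)-1,4-dioxo-3-(propan-2-yl)-1,4-dihydronaphthalen-2-yl acetate)
Conditions: Ac2O, pyridine, DMAP (cat.), CH2Cl2, 0 → 23 °C
Reagents that add atoms: acetic anhydride, CC(=O)OC(C)=O
Why: DMAP-catalysed O-acylation of the acidic vinylogous-acid hydroxyl of the hydroxyquinone should proceed under non-acidic conditions that spare the isopropenyl group.

**Compound list**

1 | 3-methylphenol (m-cresol) | Cc1cccc(O)c1 | starting material
2 | 3-methylbutanoyl chloride | CC(C)CC(=O)Cl | starting material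
3 | 3-methylphenyl 3-methylbutanoate | CC(C)CC(=O)Oc1cccc(C)c1 | intermediate
4 | 1-(2-hydroxy-4-methylphenyl)-3-methylbutan-1-one | CC(C)CC(=O)c1ccc(C)cc1O | intermediate
5 | allyl bromide (3-bromoprop-1-ene) | C=CCBr | starting material
6 | 3-methyl-1-[4-methyl-2-(prop-2-en-1-yloxy)phenyl]butan-1-one | CC(C)CC(=O)c1ccc(C)cc1OCC=C | intermediate
7 | 1-[2-hydroxy-4-methyl-3-(prop-2-en-1-yl)phenyl]-3-methylbutan-1-one | CC(C)CC(=O)c1ccc(C)c(CC=C)c1O | intermediate
8 | 1-{2-hydroxy-4-methyl-3-[3-(4,4,5,5-tetramethyl-1,3,2-dioxaborolan-2-yl)propyl]phenyl}-3-methylbutan-1-one | CC(C)CC(=O)c1ccc(C)c(CCCB2OC(C)(C)C(C)(C)O2)c1O | intermediate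
9 | 2-bromopropene | CC(Br)=C | starting material
10 | 1-[2-hydroxy-4-methyl-3-(4-methylpent-4-en-1-yl)phenyl]-3-methylbutan-1-one | CC(C)CC(=O)c1ccc(C)c(CCCC(C)=C)c1O | intermediate
11 | 3-methyl-6-(3-methylbutanoyl)-2-(4-methylpent-4-en-1-yl)phenyl trifluoromethanesulfonate | CC(C)CC(=O)c1ccc(C)c(CCCC(C)=C)c1OS(=O)(=O)C(F)(F)F | intermediate
12 | (2-tert-butoxy-2-oxoethyl)zinc chloride | CC(C)(C)OC(=O)C[Zn]Cl | starting material
13 | tert-butyl [3-methyl-6-(3-methylbutanoyl)-2-(4-methylpent-4-en-1-yl)phenyl]acetate | CC(C)CC(=O)c1ccc(C)c(CCCC(C)=C)c1CC(=O)OC(C)(C)C | intermediate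
14 | 6-methyl-5-(4-methylpent-4-en-1-yl)-2-(propan-2-yl)naphthalene-1,3-diol | CC(C)c1c(O)cc2c(CCCC(C)=C)c(C)ccc2c1O | intermediate
15 | salvipisone, 3-hydroxy-6-methyl-5-(4-methylpent-4-en-1-yl)-2-(propan-2-yl)naphthalene-1,4-dione | C=C(C)CCCc1c(C)ccc2c1C(=O)C(O)=C(C(C)C)C2=O | intermediate
16 | acetylsalvipisone, 7-methyl-8-(4-methylpent-4-en-1-yl)-1,4-dioxo-3-(propan-2-yl)-1,4-dihydronaphthalen-2-yl acetate | C=C(C)CCCc1c(C)ccc2c1C(=O)C(OC(C)=O)=C(C(C)C)C2=O | target

**Step count and risks**

Total step count: 8. Longest linear sequence: 8 steps (1 → 16).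

Steps most likely to fail:

Step 7. Transmetalation and reductive elimination at the arylpalladium, which carries substituents on both ortho carbons, may be slow. In that case 1,2-addition of the zinc enolate to the aryl ketone or loss of the triflate by hydrolysis could take over. The fallback sets out from 11 and returns to the route at 15, with the polarity of the C8a–C1 coupling inverted so that no ester enolate meets the ketone. Miyaura borylation of 11 (B2pin2, PdCl2(dppf), KOAc, dioxane, 80 °C) should give 3-methyl-1-[4-methyl-3-(4-methylpent-4-en-1-yl)-2-(4,4,5,5-tetramethyl-1,3,2-dioxaborolan-2-yl)phenyl]butan-1-one F1. Suzuki–Miyaura coupling of this aryl boronate with ethyl bromoacetate (Pd(OAc)2, P(o-tol)3, K3PO4, THF/H2O, 23 °C) should give ethyl [3-methyl-6-(3-methylbutanoyl)-2-(4-methylpent-4-en-1-yl)phenyl]acetate F2. Treatment with NaOMe in MeOH and then O2 should carry it through diol 14 to 15.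

Step 5. Slow transmetalation of the primary alkyl boronate may let protodeboronation and β-hydride elimination from the alkylpalladium compete, and the volatile bromide may be lost. The fallback sets out from 7 and returns at 10 without any organoboron intermediate. Cross-metathesis of 7 with but-3-en-2-one (second-generation Hoveyda–Grubbs catalyst, CH2Cl2, 40 °C) should give (E)-5-[2-hydroxy-6-methyl-3-(3-methylbutanoyl)phenyl]pent-3-en-2-one F3. Conjugate reduction of the enone (H2, Pd on carbon, EtOAc, 23 °C) should give 5-[2-hydroxy-6-methyl-3-(3-methylbutanoyl)phenyl]pentan-2-one F4. Wittig methylenation of the methyl ketone (Ph3PCH3Br, KOtBu, THF, 0 °C, more than two equivalents) should then give 10; the first equivalent of ylide forms the phenoxide, which deactivates the hindered aryl ketone.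

Step 4. O-borylation of the chelated phenol and binding of the hydroxy ketone to iridium may stall the catalyst, or the ketone may be hydroborated. The fallback sets out from 7 and returns at 10, using a protected phenol and a stoichiometric dialkylborane. Silylation (TBSOTf, 2,6-lutidine, CH2Cl2, 0 °C) should give 1-{2-[(tert-butyldimethylsilyl)oxy]-4-methyl-3-(prop-2-en-1-yl)phenyl}-3-methylbutan-1-one F5. Hydroboration with 9-BBN (THF, 0 → 23 °C; the terminal alkene reacts faster than the hindered aryl ketone) should give the B-alkyl-9-borabicyclo[3.3.1]nonane F6, which is not isolated. Coupling in the same flask with 9 (PdCl2(dppf), aq. K3PO4, DMF, 50 °C) should give 1-{2-[(tert-butyldimethylsilyl)oxy]-4-methyl-3-(4-methylpent-4-en-1-yl)phenyl}-3-methylbutan-1-one F7, and tetrabutylammonium fluoride in THF should release 10.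

Further compounds
F1 | step 7 | 3-methyl-1-[4-methyl-3-(4-methylpent-4-en-1-yl)-2-(4,4,5,5-tetramethyl-1,3,2-dioxaborolan-2-yl)phenyl]butan-1-one | CC(C)CC(=O)c1ccc(C)c(CCCC(C)=C)c1B1OC(C)(C)C(C)(C)O1
F2 | step 7 | ethyl [3-methyl-6-(3-methylbutanoyl)-2-(4-methylpent-4-en-1-yl)phenyl]acetate | CCOC(=O)Cc1c(CCCC(C)=C)c(C)ccc1C(=O)CC(C)C
F3 | step 5 | (E)-5-[2-hydroxy-6-methyl-3-(3-methylbutanoyl)phenyl]pent-3-en-2-one | CC(C)CC(=O)c1ccc(C)c(C/C=C/C(C)=O)c1O
F4 | step 5 | 5-[2-hydroxy-6-methyl-3-(3-methylbutanoyl)phenyl]pentan-2-one | CC(C)CC(=O)c1ccc(C)c(CCCC(C)=O)c1O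
F5 | step 4 | 1-{2-[(tert-butyldimethylsilyl)oxy]-4-methyl-3-(prop-2-en-1-yl)phenyl}-3-methylbutan-1-one | CC(C)CC(=O)c1ccc(C)c(CC=C)c1O[Si](C)(C)C(C)(C)C
F6 | step 4 | 1-{3-[3-(9-borabicyclo[3.3.1]nonan-9-yl)propyl]-2-[(tert-butyldimethylsilyl)oxy]-4-methylphenyl}-3-methylbutan-1-one | CC(C)CC(=O)c1ccc(C)c(CCCB2C3CCCC2CCC3)c1O[Si](C)(C)C(C)(C)C
F7 | step 4 | 1-{2-[(tert-butyldimethylsilyl)oxy]-4-methyl-3-(4-methylpent-4-en-1-yl)phenyl}-3-methylbutan-1-one | CC(C)CC(=O)c1ccc(C)c(CCCC(C)=C)c1O[Si](C)(C)C(C)(C)C
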